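Numbering (clerodane): ring A = C1–C5, C10; ring B = C5–C10; lactone C18(=O)–O–C19 on C4/C5; arm C9–C11–C12(=O); furan C13–C16 with C16 bonded to C1; ring C = C1, C10, C9, C11, C12, C13, C16; α is the face of C19, β that of H10.
Cuts: C1–C16 together with C2–OH (last forward step); C12–C13 (furyl anion + aldehyde); C4–C18 and O–C18 (carbonylation, lactone); C7–O and C8–C17; C9–C11 and C10–H (reductive alkylation); C9=C10, C5–C6 and C5–C19 (aldol, Michael, hydroxymethylation).
Forward: ring A is cyclohexane-1,3-dione; ring B arises by Michael addition and a desymmetrising aldol condensation; the lactone by carbonylation of a ring A dienyl triflate; the furan is attached as a 2-silyl-3-furyl anion; ring C closes last.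
Stereochemistry: C5 from the amino-acid-catalysed aldol; C10 and C9 from dissolving-metal reduction/alkylation anti to C19; C7 and C8 from β-face hydroboration; C1 and C2 from the ring C closure.
Enabling feature: the C1=C2–C3=C4 diene of ring A, conjugated to the C18 lactone carbonyl, has its C1 terminus peri to the β-oriented C9–CH2–CO–(2-bromofuryl) arm; arylpalladation at C1 gives an allylpalladium over C2–C4 with no syn β-hydrogen (C1–H anti, C5 quaternary), so it must be opened at C2 by an oxygen nucleophile from the α face.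

Key step: step 23

Remark: compounds 29 and 30 are carried as mixtures of C12 epimers (their SMILES leave C12 open); this centre is removed in step 22.

Step 1
Reactants: 1 cyclohexane-1,3-dione; 2 pent-1-en-3-one (ethyl vinyl ketone)
Product: 3 2-(3-oxopentyl)cyclohexane-1,3-dione
Conditions: H2O, hydroquinone (cat.), 70 °C
Reagents that add atoms: none
Why: Michael addition of the vinylogous acid 1, through its enol, to the enone in water, the first stage of a Robinson-type annulation; no stereocentre is formed.

Step 2
Reactants: 3 2-(3-oxopentyl)cyclohexane-1,3-dione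
Product: 4 2-(hydroxymethyl)-2-(3-oxopentyl)cyclohexane-1,3-dione
Conditions: 37% aq. CH2O, NaHCO3 (cat.), THF–H2O, 0 °C → rt
Reagents that add atoms: formaldehyde, C=O
Why: Aldol hydroxymethylation at the one remaining acidic C2–H of the 2-alkyl-1,3-dione; the adduct cannot dehydrate because C2 becomes quaternary, and the new carbon is the future C19.

Step 3
Reactants: 4 2-(hydroxymethyl)-2-(3-oxopentyl)cyclohexane-1,3-dione
Product: 5 2-[(tert-butyldimethylsilyloxy)methyl]-2-(3-oxopentyl)cyclohexane-1,3-dione
Conditions: t-BuMe2SiOTf, 2,6-lutidine, CH2Cl2, −78 °C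
Reagents that add atoms: tert-butyldimethylsilyl trifluoromethanesulfonate, CC(C)(C)[Si](C)(C)OS(=O)(=O)C(F)(F)F
Why: Fast O-silylation of the primary alcohol with a hindered, weak base should trap the aldol adduct before retro-aldol loss of formaldehyde; silyl ether formation.

Step 4
Reactants: 5 2-[(tert-butyldimethylsilyloxy)methyl]-2-(3-oxopentyl)cyclohexane-1,3-dione
Product: 6 (8aR)-8a-[(tert-butyldimethylsilyloxy)methyl]-5-methyl-3,4,8,8a-tetrahydronaphthalene-1,6(2H,7H)-dione
Conditions: D-phenylalanine (1 equiv), (+)-camphor-10-sulfonic acid (0.5 equiv), DMF, rt → 60 °C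
Reagents that add atoms: none
Why: Hajos–Parrish–Eder–Sauer–Wiechert aldol condensation: the side-chain enamine adds to one of the two enantiotopic ring carbonyls and dehydrates to the enone, and the D-amino acid should give the 8aR centre (future C5), the mirror image of the sense shown by L-amino acids in the angular-methyl series.

Step 5
Reactants: 6 (8aR)-8a-[(tert-butyldimethylsilyloxy)methyl]-5-methyl-3,4,8,8a-tetrahydronaphthalene-1,6(2H,7H)-dione
Product: 7 enone ketal: 6 with the saturated ketone (C4) as its 1,3-dioxolane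
Conditions: (Me3SiOCH2)2, Me3SiOTf (cat.), CH2Cl2, −78 → −20 °C
Reagents that add atoms: 1,2-bis(trimethylsilyloxy)ethane, C[Si](C)(C)OCCO[Si](C)(C)C
Why: Silyl-transfer ketalisation is selective for the saturated ketone over the conjugated enone and should leave the silyl ether untouched.

Step 6
Reactants: 7 enone ketal
Product: 9 keto ester (trans-decalin; C4 dioxolane; 5α-CH2OSiMe2t-Bu; C8 ketone; 9α-CH3; 9β-CH2CO2Et; 10β-H), via lithium enolate 8 (not isolated)
Conditions: Li (2.5 equiv), NH3(l)/THF, t-BuOH (1.0 equiv), −78 °C; isoprene; then ICH2CO2Et, THF, −78 °C → rt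
Reagents that add atoms: ethyl iodoacetate, CCOC(=O)CI
Why: Dissolving-metal (Birch-type) reduction protonates C10 anti to the C5 substituent and gives the trans-fused enolate 8 regiospecifically, and its C9 alkylation should occur from the β face, away from the axial C19 carbon, so that the C9 methyl is α and the acetate arm β; reductive alkylation of an enone.

Step 7
Reactants: 9 keto ester
Product: 11 enol triflate (C7=C8; C8–OSO2CF3; otherwise as 9), via potassium enolate 10 (not isolated)
Conditions: KN(SiMe3)2, THF, −78 °C; then PhNTf2, −78 → 0 °C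
Reagents that add atoms: N-phenylbis(trifluoromethanesulfonimide), O=S(=O)(N(c1ccccc1)S(=O)(=O)C(F)(F)F)C(F)(F)F
Why: Only C7 can be deprotonated at the C8 ketone (C9 is quaternary) and the ketone is more acidic than the ester, so the enolate forms regioselectively and is O-sulfonylated; enol triflate formation.

Step 8
Reactants: 11 enol triflate
Product: 12 alkene ester (C7=C8 with C8–CH3; 9β-CH2CO2Et)
Conditions: MeZnCl, Pd(PPh3)4 (5 mol %), THF, 50 °C
Reagents that add atoms: methylzinc chloride, C[Zn]Cl
Why: Negishi cross-coupling of the hindered vinyl triflate under zerovalent palladium catalysis installs C17 and tolerates the ester, ketal and silyl ether.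

Step 9
Reactants: 12 alkene ester
Product: 13 alkene alcohol (9β-CH2CH2OH)
Conditions: LiAlH4, THF, 0 °C
Reagents that add atoms: none
Why: Hydride reduction of the ethyl ester to the primary C12 alcohol; the ketal, silyl ether and trisubstituted alkene are inert.

Step 10
Reactants: 13 alkene alcohol
Product: 14 bis(silyl ether) alkene (C12–OSiMe2t-Bu and C19–OSiMe2t-Bu)
Conditions: t-BuMe2SiCl, imidazole, DMF, rt
Reagents that add atoms: tert-butyldimethylsilyl chloride, CC(C)(C)[Si](C)(C)Cl
Why: Standard silylation of the primary alcohol, so that only the C7 hydroxyl formed next is acetylated.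

Step 11
Reactants: 14 bis(silyl ether) alkene
Product: 16 7β-alcohol (7β-OH; 8α-CH3; 8β-H), via alkylborane 15 (not isolated)
Conditions: BH3·THF, THF, 0 °C → rt; then NaOH, H2O2, 0 °C → rt
Reagents that add atoms: hydrogen peroxide, OO
Why: Hydroboration–oxidation: boron adds to the less substituted C7 and hydrogen to C8, syn and from the β face because the α face of ring B is covered by the axial C19 and C20 carbons, and oxidation with retention gives the 7β-alcohol and the 8α-methyl group.

Step 12
Reactants: 16 7β-alcohol
Product: 17 7β-acetate ketal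
Conditions: Ac2O, pyridine, DMAP (cat.), CH2Cl2, rt
Reagents that add atoms: acetic anhydride, CC(=O)OC(C)=O
Why: DMAP-catalysed acylation of the equatorial secondary alcohol; this acetate is carried to the target.

Step 13
Reactants: 17 7β-acetate ketal
Product: 18 7β-acetoxy C4 ketone
Conditions: I2 (10 mol %), acetone, rt
Reagents that add atoms: none
Why: Iodine-catalysed transketalisation to acetone removes the dioxolane under near-neutral conditions that should spare both silyl ethers and the acetate.

Step 14
Reactants: 18 7β-acetoxy C4 ketone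
Product: 19 7β-acetoxy 2-en-4-one (C2=C3 conjugated to the C4 ketone)
Conditions: 2-iodoxybenzoic acid (1.5 equiv), PhF–DMSO (2:1), 70 °C
Reagents that add atoms: none
Why: Dehydrogenation of the ketone by the hypervalent iodine oxidant through its enol; only C3 carries α-hydrogens (C5 is quaternary), so the C2=C3 enone is the only possible product.

Step 15
Reactants: 19 7β-acetoxy 2-en-4-one
Product: 20 dienyl triflate (C1=C2 and C3=C4; C4–OSO2CF3)
Conditions: Tf2O, 2,6-di-tert-butyl-4-methylpyridine, CH2Cl2, 0 °C → rt
Reagents that add atoms: trifluoromethanesulfonic anhydride, O=S(=O)(OS(=O)(=O)C(F)(F)F)C(F)(F)F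
Why: O-Sulfonylation of the enone and loss of the γ-hydrogen at C1, the only enolisable position, gives the 2-triflyloxy-1,3-diene, which is the C1=C2/C3=C4 diene of ring A; dienyl triflate formation from an enone.

Step 16
Reactants: 20 dienyl triflate
Product: 21 methyl dienoate (C4–CO2CH3; C1=C2 and C3=C4; both silyl ethers and the 7β-acetate kept)
Conditions: Pd(OAc)2 (5 mol %), 1,3-bis(diphenylphosphino)propane, CO (1 atm), Et3N, MeOH–DMF, 60 °C
Reagents that add atoms: carbon monoxide, [C-]#[O+]; methanol, CO
Why: Palladium-catalysed alkoxycarbonylation of the dienyl triflate (oxidative addition, CO insertion, methanolysis of the acylpalladium) introduces C18 at C4.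

Step 17
Reactants: 21 methyl dienoate
Product: 23 hydroxy dienyl lactone (18,19-olide; C1=C2 and C3=C4; 7β-OAc; C12–OH), via dihydroxy ester 22 (not isolated)
Conditions: HF·pyridine, pyridine, THF, 0 °C → rt; then p-TsOH·H2O (cat.), CH2Cl2, rt
Reagents that add atoms: none
Why: Fluoride cleaves both primary silyl ethers and the C19 hydroxyl, held next to the C18 ester across the C4–C5 bond, closes the five-membered lactone with loss of methanol (acid-completed lactonisation), while the C12 hydroxyl cannot reach the ester.

Step 18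
Reactants: 23 hydroxy dienyl lactone
Product: 24 aldehyde (C12 = CHO)
Conditions: Dess–Martin periodinane, NaHCO3, CH2Cl2, 0 °C → rt
Reagents that add atoms: none
Why: Dess–Martin oxidation of the primary alcohol under buffered conditions that should not touch the dienyl lactone or the acetate.

Step 19
Reactants: 25 3-bromofuran
Product: 27 3-bromo-2-(trimethylsilyl)furan, via 3-bromo-2-lithiofuran 26 (not isolated)
Conditions: LiN(i-Pr)2, THF, −78 °C; then Me3SiCl, −78 °C → rt
Reagents that add atoms: chlorotrimethylsilane, C[Si](C)(C)Cl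
Why: Amide-base deprotonation of 3-bromofuran occurs at C2 (next to oxygen and bromine) and the anion is silylated; the silyl group blocks C2 and later directs the halogen to that carbon.

Step 20
Reactants: 24 aldehyde; 27 3-bromo-2-(trimethylsilyl)furan
Product: 29 silylfuryl carbinol (C12–OH bearing the 2-(trimethylsilyl)furan-3-yl group; C12 epimers), via aryllithium 28 (not isolated)
Conditions: 27, n-BuLi, THF, −78 °C; then 24, THF, −78 °C; sat. NH4Cl at −78 °C
Reagents that add atoms: none
Why: Bromine–lithium exchange gives an aryllithium that cannot isomerise to the 2-lithio form because C2 is silylated, and at −78 °C it should add to the aldehyde much faster than to the lactone or acetate; 1,2-addition forms the C12–C13 bond.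

Step 21
Reactants: 29 silylfuryl carbinol
Product: 30 bromofuryl carbinol (C12–OH bearing the 2-bromofuran-3-yl group; C12 epimers)
Conditions: N-bromosuccinimide (1.05 equiv), NaHCO3, THF, −40 → 0 °C, dark
Reagents that add atoms: N-bromosuccinimide, O=C1CCC(=O)N1Br
Why: Electrophilic ipso-bromodesilylation: bromine attacks the silyl-bearing C2 of the 3-alkylfuran (β-silyl-stabilised cation) and silicon is lost, which places the halide at C16 regiospecifically, while the electron-poor dienyl lactone should not react.

Step 22
Reactants: 30 bromofuryl carbinol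
Product: 31 bromofuryl ketone (C12 ketone; 2-bromofuran-3-yl; ring A dienyl lactone; 7β-OAc)
Conditions: Dess–Martin periodinane, NaHCO3, CH2Cl2, 0 °C → rt
Reagents that add atoms: none
Why: Dess–Martin oxidation of the furyl carbinol removes the C12 stereocentre and turns the bromofuran into a vinylogous acyl bromide that should add readily to zerovalent palladium.

Step 23
Reactants: 31 bromofuryl ketone
Product: 33 CNP0182929.2 (target), via allyl hydrogen carbonate 32 (not isolated)
Conditions: Pd(PPh3)4 (10 mol %), KHCO3 (3 equiv), degassed DMF–H2O (9:1), 70 °C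
Reagents that add atoms: potassium hydrogencarbonate, [K+].OC([O-])=O
Why: Zerovalent palladium inserts into the C16–Br bond, the furylpalladium bromide adds syn across C1=C2 of the ring A dienyl lactone with the furyl carbon going to C1, and the η3-allylpalladium over C2–C3–C4 is opened at C2 by hydrogencarbonate on the face opposite to palladium, after which 32 loses CO2 and zerovalent palladium is returned. The closest known reaction type is the Heck cyclisation onto a 1,3-diene with capture of the allylpalladium intermediate by an external oxygen nucleophile (Heck/Tsuji–Trost cascade), here with hydrogencarbonate as the hydroxide equivalent known from allylic substitution. Ring C closes by 7-exo-trig carbopalladation; the 8-endo mode would give a non-allylic alkylpalladium and is not expected. C1 is set by the tether, since the C9 arm is β and peri to C1 so that furyl and palladium can reach only the β face (also the open one, the α face being covered by the axial C19 and C20 carbons), and C2 is set by outer-sphere attack anti to palladium, which puts oxygen α, trans to the new C1–C16 bond. β-Hydride elimination cannot compete because the C1 hydrogen is anti to palladium and C4 bears only the quaternary C5 and the C18 carbonyl, and attack at C2 instead of C4 is secured by the full substitution of C4 and the return of the conjugated C3=C4 lactone. The step also needs the C7 acetate and the lactone to survive, which the weak base and the neutral catalyst should allow.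

Compound list
1 | cyclohexane-1,3-dione | O=C1CCCC(=O)C1 | starting material
2 | pent-1-en-3-one (ethyl vinyl ketone) | CCC(=O)C=C | starting material
3 | 2-(3-oxopentyl)cyclohexane-1,3-dione | CCC(=O)CCC1C(=O)CCCC1=O | intermediate
4 | 2-(hydroxymethyl)-2-(3-oxopentyl)cyclohexane-1,3-dione | CCC(=O)CCC1(CO)C(=O)CCCC1=O | intermediate
5 | 2-[(tert-butyldimethylsilyloxy)methyl]-2-(3-oxopentyl)cyclohexane-1,3-dione | CCC(=O)CCC1(CO[Si](C)(C)C(C)(C)C)C(=O)CCCC1=O | intermediate
6 | (8aR)-8a-[(tert-butyldimethylsilyloxy)methyl]-5-methyl-3,4,8,8a-tetrahydronaphthalene-1,6(2H,7H)-dione | O=C1CC[C@@]2(CO[Si](C)(C)C(C)(C)C)C(=O)CCCC2=C1C | intermediate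
7 | enone ketal: 6 with the C4 ketone as 1,3-dioxolane | O=C1CC[C@@]2(CO[Si](C)(C)C(C)(C)C)C3(OCCO3)CCCC2=C1C | intermediate
8 | lithium C8/C9 enolate of the trans-fused (10β-H) decalone from 7 | [Li]OC=1CC[C@@]2(CO[Si](C)(C)C(C)(C)C)C3(OCCO3)CCC[C@@H]2C=1C | intermediate (not isolated)
9 | keto ester: C4 dioxolane, 5α-CH2OSiMe2t-Bu, C8 ketone, 9α-CH3, 9β-CH2CO2Et, 10β-H | O=C1CC[C@@]2(CO[Si](C)(C)C(C)(C)C)C3(OCCO3)CCC[C@@H]2[C@@]1(C)CC(=O)OCC | intermediate
10 | potassium C7/C8 enolate of 9 | [K]OC1=CC[C@@]2(CO[Si](C)(C)C(C)(C)C)C3(OCCO3)CCC[C@@H]2[C@@]1(C)CC(=O)OCC | intermediate (not isolated)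
11 | enol triflate of 9 (C7=C8, C8–OSO2CF3) | O=S(=O)(OC1=CC[C@@]2(CO[Si](C)(C)C(C)(C)C)C3(OCCO3)CCC[C@@H]2[C@@]1(C)CC(=O)OCC)C(F)(F)F | intermediate
12 | alkene ester (C7=C8, C8–CH3, 9β-CH2CO2Et) | CC1=CC[C@@]2(CO[Si](C)(C)C(C)(C)C)C3(OCCO3)CCC[C@@H]2[C@@]1(C)CC(=O)OCC | intermediate
13 | alkene alcohol (9β-CH2CH2OH) | CC1=CC[C@@]2(CO[Si](C)(C)C(C)(C)C)C3(OCCO3)CCC[C@@H]2[C@@]1(C)CCO | intermediate
14 | bis(silyl ether) alkene (C12 and C19 silyl ethers) | CC1=CC[C@@]2(CO[Si](C)(C)C(C)(C)C)C3(OCCO3)CCC[C@@H]2[C@@]1(C)CCO[Si](C)(C)C(C)(C)C | intermediate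
15 | alkylborane (7β-BH2, 8α-CH3, 8β-H) | B[C@H]1C[C@@]2(CO[Si](C)(C)C(C)(C)C)C3(OCCO3)CCC[C@@H]2[C@@](C)(CCO[Si](C)(C)C(C)(C)C)[C@@H]1C | intermediate (not isolated)
16 | 7β-alcohol (8α-CH3, C4 dioxolane, two silyl ethers) | O[C@H]1C[C@@]2(CO[Si](C)(C)C(C)(C)C)C3(OCCO3)CCC[C@@H]2[C@@](C)(CCO[Si](C)(C)C(C)(C)C)[C@@H]1C | intermediate
17 | 7β-acetate ketal | CC(=O)O[C@H]1C[C@@]2(CO[Si](C)(C)C(C)(C)C)C3(OCCO3)CCC[C@@H]2[C@@](C)(CCO[Si](C)(C)C(C)(C)C)[C@@H]1C | intermediate
18 | 7β-acetoxy C4 ketone | CC(=O)O[C@H]1C[C@@]2(CO[Si](C)(C)C(C)(C)C)C(=O)CCC[C@@H]2[C@@](C)(CCO[Si](C)(C)C(C)(C)C)[C@@H]1C | intermediate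
19 | 7β-acetoxy 2-en-4-one | CC(=O)O[C@H]1C[C@@]2(CO[Si](C)(C)C(C)(C)C)C(=O)C=CC[C@@H]2[C@@](C)(CCO[Si](C)(C)C(C)(C)C)[C@@H]1C | intermediate
20 | dienyl triflate (C1=C2, C3=C4, C4–OSO2CF3) | CC(=O)O[C@H]1C[C@@]2(CO[Si](C)(C)C(C)(C)C)C(OS(=O)(=O)C(F)(F)F)=CC=C[C@@H]2[C@@](C)(CCO[Si](C)(C)C(C)(C)C)[C@@H]1C | intermediate
21 | methyl dienoate (C4–CO2CH3, C1=C2, C3=C4) | CC(=O)O[C@H]1C[C@@]2(CO[Si](C)(C)C(C)(C)C)C(C(=O)OC)=CC=C[C@@H]2[C@@](C)(CCO[Si](C)(C)C(C)(C)C)[C@@H]1C | intermediate
22 | dihydroxy methyl dienoate (C12–OH, C19–OH) | CC(=O)O[C@H]1C[C@@]2(CO)C(C(=O)OC)=CC=C[C@@H]2[C@@](C)(CCO)[C@@H]1C | intermediate (not isolated)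
23 | hydroxy dienyl lactone (18,19-olide, C1=C2, C3=C4, 7β-OAc, C12–OH) | CC(=O)O[C@H]1C[C@@]23COC(=O)C2=CC=C[C@@H]3[C@@](C)(CCO)[C@@H]1C | intermediate
24 | aldehyde (C12 = CHO) | CC(=O)O[C@H]1C[C@@]23COC(=O)C2=CC=C[C@@H]3[C@@](C)(CC=O)[C@@H]1C | intermediate
25 | 3-bromofuran | Brc1ccoc1 | starting material
26 | 3-bromo-2-lithiofuran | [Li]c1occc1Br | intermediate (not isolated)
27 | 3-bromo-2-(trimethylsilyl)furan | C[Si](C)(C)c1occc1Br | intermediate
28 | [2-(trimethylsilyl)furan-3-yl]lithium | [Li]c1ccoc1[Si](C)(C)C | intermediate (not isolated)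
29 | silylfuryl carbinol (C12–OH, 2-(trimethylsilyl)furan-3-yl; C12 epimers) | CC(=O)O[C@H]1C[C@@]23COC(=O)C2=CC=C[C@@H]3[C@@](C)(CC(O)c2ccoc2[Si](C)(C)C)[C@@H]1C | intermediate
30 | bromofuryl carbinol (C12–OH, 2-bromofuran-3-yl; C12 epimers) | CC(=O)O[C@H]1C[C@@]23COC(=O)C2=CC=C[C@@H]3[C@@](C)(CC(O)c2ccoc2Br)[C@@H]1C | intermediate
31 | bromofuryl ketone (C12 ketone, 2-bromofuran-3-yl, ring A dienyl lactone, 7β-OAc) | CC(=O)O[C@H]1C[C@@]23COC(=O)C2=CC=C[C@@H]3[C@@](C)(CC(=O)c2ccoc2Br)[C@@H]1C | intermediate
32 | C2 hydrogen carbonate of the target | CC(=O)O[C@H]1C[C@@]23COC(=O)C2=C[C@H](OC(=O)O)[C@H]2c4occc4C(=O)C[C@@](C)([C@@H]1C)[C@@H]23 | intermediate (not isolated)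
33 | CNP0182929.2, (1S,2S,5S,7S,8S,9R,10R) in the numbering above: 1β-C16, 2α-OH, 7β-OAc, 8α-CH3, 9α-CH3, 10β-H | CC(=O)O[C@H]1C[C@@]23COC(=O)C2=C[C@H](O)[C@H]2c4occc4C(=O)C[C@@](C)([C@@H]1C)[C@@H]23 | target

Total step count: 23 (22 in the main line and one for reagent 27).
Longest linear sequence: 22 steps (steps 1–18 and 20–23, from 1 to 33).

Steps most likely to fail

1. Step 23. Capture of the allylpalladium intermediate by the weak oxygen nucleophile may be too slow, so that the catalyst is diverted to protodehalogenation, or oxygen may be delivered from palladium on the same face and give the C2 epimer. The fallback sets out from 31 and returns to 33. Ring closure is separated from hydroxyl release: cyclisation under anhydrous carboxylate-capture conditions (Pd(OAc)2, PPh3, sodium methoxyacetate, LiCl, DMF, 80 °C; chloride keeps the carboxylate off palladium so that it attacks anti) should give the C2 methoxyacetate of the target F1. Selective methanolysis of the methoxyacetate in the presence of the C7 acetate (Yb(OTf)3, MeOH, 0 °C → rt) should then give 33.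

2. Step 20. The aryllithium may lose chemoselectivity and attack the lactone or acetate carbonyl, or enolise the aldehyde. The fallback sets out from 24 and returns to 29 by a Nozaki–Hiyama–Kishi coupling. Aryllithium 28 is quenched with I2 to give 3-iodo-2-(trimethylsilyl)furan F2, which is coupled with 24 using CrCl2 (excess) and NiCl2 (cat.) in DMF at rt; the organochromium species adds only to aldehydes and should give 29.

3. Step 21. Bromine may attack the free C5 position of the furan or cause oxidative opening of the furyl carbinol instead of ipso substitution. The fallback sets out from 24 and returns to 30, bringing the bromine in with the nucleophile. 3-Iodo-2-(trimethylsilyl)furan F2 (made as above) is ipso-brominated on the simple furan (N-bromosuccinimide, MeCN, 0 °C) to 2-bromo-3-iodofuran F3. Selective iodine–magnesium exchange (i-PrMgCl·LiCl, THF, −40 °C) gives (2-bromofuran-3-yl)magnesium chloride F4, which adds to 24 at −78 °C and should give 30 directly, bypassing 29.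

Further compounds
F1 | step 23 | C2 methoxyacetate of the target | CC(=O)O[C@H]1C[C@@]23COC(=O)C2=C[C@H](OC(=O)COC)[C@H]2c4occc4C(=O)C[C@@](C)([C@@H]1C)[C@@H]23
F2 | step 20 | 3-iodo-2-(trimethylsilyl)furan | C[Si](C)(C)c1occc1I
F3 | step 21 | 2-bromo-3-iodofuran | Brc1occc1I
F4 | step 21 | (2-bromofuran-3-yl)magnesium chloride | Cl[Mg]c1ccoc1Br
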